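The cycloheptane is assembled as a cyclohexene plus one carbon. C8, the lone ring methylene between the lactone-bearing carbon C7 and the carbinol carbon C9, is delivered as dibromocarbene to the C7=C9 double bond of a tartrate-derived cyclohexene that already holds the C1, C5, C6 and C10 stereocentres. This closes a cyclopropane by forming C7-C8 and C8-C9 at once; silver-assisted electrocyclic opening then cuts the temporary C7-C9 bond, and water takes the 2-bromoallyl cation at C9. The C7=C8 bromoalkene so formed accepts the methylene-lactone carbons by radical cyclisation from O6. The precursor, a bicyclic cyclohexene acetonide, comes from ring-closing metathesis.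

Key step: step 12

Remark on numbering: the target is numbered as a 4,5-seco-guaianolide. Carbocycle: C1 (tertiary carbinol), C5 (acyloxy), C6 (lactone oxygen), C7 (ring fusion), C8 (CH2), C9 (CHOH), C10 (CHMe). Side chain: C2 (C=O), C3, C4 (CHOH), C15. Lactone: C11, C12 (C=O), C13 (=CH2). C14 is the methyl on C10. The beta face of the carbocycle carries O5 and O9; the alpha face carries O6, the C1 hydroxyl, C11 and C14. rt = room temperature.

Assumption: the oxygen of the trans-dioxolane does not chelate the boron or cerium reagents, so additions next to it follow the Felkin-Anh/Cornforth sense.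

Step 1
Reactants: 1 (4R,5R)-2,2-dimethyl-1,3-dioxolane-4,5-dimethanol
Product: 2 mono-(4-methoxybenzyl) ether of diol 1
Conditions: NaH (1 equiv), 4-methoxybenzyl chloride (1 equiv), DMF, 0 °C to rt
Reagents that add atoms: 4-methoxybenzyl chloride, COc1ccc(CCl)cc1
Why: Williamson etherification of the mono-alkoxide of the C2-symmetric diol, in which both hydroxyls are equivalent, so one mono-ether results and no stereocentre is touched.

Step 2
Reactants: 2 mono-(4-methoxybenzyl) ether
Product: 3 (4S,5R)-5-[(4-methoxybenzyloxy)methyl]-2,2-dimethyl-1,3-dioxolane-4-carbaldehyde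
Conditions: Dess-Martin periodinane, CH2Cl2, 0 °C to rt
Reagents that add atoms: none
Why: Dess-Martin oxidation should give the alpha-alkoxy aldehyde under neutral conditions that do not epimerise it.

Step 3
Reactants: 3 aldehyde
Product: 4 (4R,5R)-4-[(4-methoxybenzyloxy)methyl]-2,2-dimethyl-5-vinyl-1,3-dioxolane
Conditions: Ph3PCH3Br, KN(SiMe3)2, THF, -78 to 0 °C
Reagents that add atoms: methyltriphenylphosphonium bromide, C[P+](c1ccccc1)(c1ccccc1)c1ccccc1.[Br-]
Why: Wittig methylenation with the non-stabilised ylide installs the vinyl group whose inner carbon is C7, and at low temperature it should outrun epimerisation of the trans-dioxolane aldehyde.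

Step 4
Reactants: 4 vinyl dioxolane 4-methoxybenzyl ether
Product: 5 [(4R,5R)-2,2-dimethyl-5-vinyl-1,3-dioxolan-4-yl]methanol
Conditions: DDQ, CH2Cl2/pH 7 buffer, 0 °C to rt
Reagents that add atoms: none
Why: oxidative cleavage of the electron-rich benzyl ether by DDQ leaves the vinyl group and the acetonide untouched.

Step 5
Reactants: 5 primary alcohol
Product: 6 (4S,5R)-2,2-dimethyl-5-vinyl-1,3-dioxolane-4-carbaldehyde
Conditions: Dess-Martin periodinane, CH2Cl2, 0 °C to rt
Reagents that add atoms: none
Why: Dess-Martin oxidation gives the C1 aldehyde, which is used at once to avoid epimerisation at C5.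

Step 6
Reactants: 6 aldehyde; 7 (Z)-crotylboronic acid pinacol ester
Product: 8 homoallylic alcohol (1R,2S)-1-[(4R,5R)-2,2-dimethyl-5-vinyl-1,3-dioxolan-4-yl]-2-methylbut-3-en-1-ol
Conditions: toluene, 4 Å molecular sieves, -78 °C to rt; then H2O
Reagents that add atoms: none
Why: allylboration through a closed chair (Zimmerman-Traxler) transition state, in which the Z-crotyl geometry puts the new methyl (C10) syn to the new hydroxyl (C1) and Felkin-Anh/Cornforth attack puts that hydroxyl anti to O5, which together fix C10; any minor facial isomer is removed by chromatography here.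

Step 7
Reactants: 8 homoallylic alcohol (1,7-diene)
Product: 9 cyclohexenol (3aR,4R,5S,7aR)-2,2,5-trimethyl-3a,4,5,7a-tetrahydro-1,3-benzodioxol-4-ol
Conditions: second-generation Grubbs catalyst RuCl2(=CHPh)(PCy3)(H2IMes) (5 mol %), CH2Cl2, 40 °C
Reagents that add atoms: none
Why: ring-closing metathesis of the two vinyl groups closes the six-membered ring C1-C5-C6-C7-C9-C10 with loss of ethene; the C7=C9 bond made here is the temporary bond of the plan.

Step 8
Reactants: 9 cyclohexenol
Product: 10 cyclohexenone (3aS,5S,7aR)-2,2,5-trimethyl-5,7a-dihydro-1,3-benzodioxol-4(3aH)-one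
Conditions: Dess-Martin periodinane, pyridine, CH2Cl2, 0 °C; used crude
Reagents that add atoms: none
Why: buffered Dess-Martin oxidation gives the beta,gamma-unsaturated ketone without the acid or base that would move the double bond into conjugation or epimerise C10 or C5.

Step 9
Reactants: 11 (R)-but-3-yn-2-ol
Product: 12 (R)-(but-3-yn-2-yloxy)(tert-butyl)dimethylsilane
Conditions: tert-butyldimethylsilyl chloride, imidazole, DMF, rt
Reagents that add atoms: tert-butyldimethylsilyl chloride, CC(C)(C)[Si](C)(C)Cl
Why: standard silylation protects the C4 hydroxyl of the side-chain building block, whose stereocentre comes from the chiral pool.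

Step 10
Reactants: 10 cyclohexenone; 12 silyl-protected alkyne
Product: 15 tertiary propargylic alcohol (3aS,4R,5S,7aR)-4-[(3R)-3-(tert-butyldimethylsilyloxy)but-1-ynyl]-2,2,5-trimethyl-3a,4,5,7a-tetrahydro-1,3-benzodioxol-4-ol, via lithium acetylide 13 (not isolated), via dichlorocerium acetylide 14 (not isolated)
Conditions: 12, n-BuLi, THF, -78 °C; CeCl3, -78 °C; then 10, -78 °C; aq NH4Cl
Reagents that add atoms: none
Why: organocerium 1,2-addition, which is weakly basic and suppresses enolisation; the trans-fused acetonide locks the half-chair, and the slim acetylide should attack axially from the beta face, anti to the pseudoaxial C10 methyl and the axial C5 hydrogen, which sets C1 with the alkynyl group beta and the hydroxyl alpha.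

Step 11
Reactants: 15 tertiary propargylic alcohol
Product: 16 triethylsilyl ether of 15
Conditions: triethylsilyl triflate, 2,6-lutidine, CH2Cl2, -40 to 0 °C
Reagents that add atoms: triethylsilyl trifluoromethanesulfonate, CC[Si](CC)(CC)OS(=O)(=O)C(F)(F)F
Why: silyl triflate silylation of the hindered tertiary hydroxyl masks it against the carbene and the base of step 12.

Step 12
Reactants: 16 cyclohexene triethylsilyl ether; 17 bromoform
Product: 18 gem-dibromocyclopropane (CBr2 carbon C8 bridging C7 and C9 on the beta face of the six-membered ring)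
Conditions: CHBr3, 50% aq NaOH, BnEt3NCl (cat.), CH2Cl2, 0 °C to rt
Reagents that add atoms: none
Why: Dibromocarbene, generated by alpha-elimination of bromoform under phase-transfer conditions, adds to the C7=C9 double bond of 16 in a concerted suprafacial (2+1) cheletropic cycloaddition that forms C8-C9 and C7-C8 at once; the closest known reaction type is the dihalocarbene cyclopropanation of oxygenated cyclohexenes. The three-membered ring closes in this single cheletropic event and is necessarily cis-fused to the six-membered ring. The new stereocentres C7 and C9 are set together by approach of the carbene to the beta face, anti to the pseudoaxial C10 methyl and to O6, which both lie on the alpha face; this facial choice is not critical, because both centres become trigonal again in step 13. The selectivity that matters is chemoselectivity: the internal alkyne, flanked by a quaternary and a silyloxy-bearing carbon, is a far poorer carbene acceptor than the cis-disubstituted alkene, and the tertiary hydroxyl is masked so that no reaction at oxygen can occur. The gem-dibromide also programmes the next step, since only the endo bromide can leave with disrotatory opening to a cis-cycloheptenyl cation.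

Step 13
Reactants: 18 gem-dibromocyclopropane
Product: 19 ring-expanded 8-bromocyclohept-7-en-9-ol (9-hydroxyl beta; 1-O-triethylsilyl; 5,6-O-isopropylidene)
Conditions: AgBF4, CaCO3, acetone/H2O (4:1), rt to 40 °C, dark
Reagents that add atoms: water, O
Why: silver-assisted loss of the endo bromide with disrotatory electrocyclic opening cuts the C7-C9 bond and gives the 2-bromoallyl cation of the seven-membered ring, which water should take at C9, the terminus remote from the inductively deactivating O6, from the beta face anti to the C10 methyl and the C1 silyloxy group, so setting C9.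

Step 14
Reactants: 19 bromocycloheptenol
Product: 20 9-O-tert-butyldimethylsilyl ether of 19
Conditions: tert-butyldimethylsilyl triflate, 2,6-lutidine, CH2Cl2, -78 to 0 °C
Reagents that add atoms: tert-butyldimethylsilyl trifluoromethanesulfonate, CC(C)(C)[Si](C)(C)OS(=O)(=O)C(F)(F)F
Why: silyl triflate silylation protects the hindered secondary allylic hydroxyl at C9 for the later acetalisation and oxidation.

Step 15
Reactants: 20 bis-silyl ether acetonide
Product: 21 1,5,6-triol (acetonide and triethylsilyl group removed; both tert-butyldimethylsilyl ethers kept)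
Conditions: AcOH/THF/H2O (3:1:1), 45 °C
Reagents that add atoms: none
Why: mild acid hydrolysis cleaves the strained trans-fused acetonide and the acid-labile triethylsilyl ether much faster than the two secondary tert-butyldimethylsilyl ethers.

Step 16
Reactants: 21 triol with internal alkyne
Product: 23 alpha-hydroxy ketone (C2 ketone; 1,5,6-triol), via cyclic carbonate 22 (not isolated)
Conditions: AgOAc (10 mol %), DBU, CO2 (1 MPa), MeCN, rt; then H2O, 40 °C
Reagents that add atoms: carbon dioxide, O=C=O; water, O
Why: silver-catalysed carboxylative cyclisation, in which the carbonate formed from the tertiary propargylic hydroxyl adds 5-exo-dig to the silver-activated alkyne so that oxygen is delivered to C2 only, and hydrolysis with loss of CO2 then unveils the C2 ketone.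

Step 17
Reactants: 23 alpha-hydroxy ketone triol; 24 methoxyallene
Product: 25 6-O-(2-bromo-1-methoxyprop-2-enyl) mixed acetal of 23 (both acetal epimers)
Conditions: N-bromosuccinimide, CH2Cl2, -78 to -20 °C
Reagents that add atoms: N-bromosuccinimide, O=C1CCC(=O)N1Br
Why: bromoalkoxylation of the allene: bromonium attack at the central allene carbon gives a methoxy-stabilised cation that should be trapped by the least hindered hydroxyl, the allylic C6 hydroxyl, since the C5 hydroxyl is neopentyl-like next to the quaternary C1 and the C1 hydroxyl is tertiary.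

Step 18
Reactants: 25 bromoacetal
Product: 28 cis-fused 12-methoxy-13-methylene lactol ether (C8 now CH2), via ring bromide 26 (not isolated), via debrominated acetal 27 (not isolated)
Conditions: Bu3SnH (slow addition), AIBN (cat.), benzene, 80 °C
Reagents that add atoms: none
Why: tin hydride radical chain of the Ueno-Stork type with a vinyl radical: the C11 radical closes 5-exo-trig on C7 from the alpha face to which it is tethered through O6, so the new five-membered ring is cis-fused and C7 is set, and both C-Br bonds are reduced whichever reacts first.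

Step 19
Reactants: 28 lactol ether with free C5 hydroxyl; 29 (S)-2-methylbutanoic acid
Product: 30 5-O-[(S)-2-methylbutanoyl] ester of 28
Conditions: N,N'-dicyclohexylcarbodiimide, DMAP (cat.), CH2Cl2, rt
Reagents that add atoms: none
Why: Steglich esterification of the only secondary hydroxyl left (C5); the tertiary C1 hydroxyl does not react and the alpha-stereocentre of the acid is not enolised under these conditions.

Step 20
Reactants: 30 ester with methyl acetal
Product: 31 alpha-methylene lactone 4-O/9-O-bis(tert-butyldimethylsilyl) ether of the target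
Conditions: CrO3, H2SO4, H2O, acetone, 0 °C
Reagents that add atoms: water, O
Why: Jones oxidation hydrolyses the allylic methyl acetal to the lactol and oxidises it to the alpha-methylene-gamma-lactone; no free secondary alcohol is present and the tertiary hydroxyl is inert.

Step 21
Reactants: 31 bis-silyl ether
Product: 32 CNP0291806.4 (target)
Conditions: HF·pyridine, pyridine, THF, 0 °C to rt
Reagents that add atoms: none
Why: buffered fluoride cleavage removes both silyl ethers under mildly acidic conditions that should spare the alpha-methylene lactone, the ester and the beta-hydroxy ketone.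

Compound list
1 | (4R,5R)-2,2-dimethyl-1,3-dioxolane-4,5-dimethanol (2,3-O-isopropylidene-threitol of the R,R series) | OC[C@H]1OC(C)(C)O[C@@H]1CO | starting material
2 | [(4R,5R)-5-{[(4-methoxybenzyl)oxy]methyl}-2,2-dimethyl-1,3-dioxolan-4-yl]methanol | COc1ccc(COC[C@H]2OC(C)(C)O[C@@H]2CO)cc1 | intermediate
3 | (4S,5R)-5-{[(4-methoxybenzyl)oxy]methyl}-2,2-dimethyl-1,3-dioxolane-4-carbaldehyde | COc1ccc(COC[C@H]2OC(C)(C)O[C@@H]2C=O)cc1 | intermediate
4 | (4R,5R)-4-{[(4-methoxybenzyl)oxy]methyl}-2,2-dimethyl-5-vinyl-1,3-dioxolane | COc1ccc(COC[C@H]2OC(C)(C)O[C@@H]2C=C)cc1 | intermediate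
5 | [(4R,5R)-2,2-dimethyl-5-vinyl-1,3-dioxolan-4-yl]methanol | OC[C@H]1OC(C)(C)O[C@@H]1C=C | intermediate
6 | (4S,5R)-2,2-dimethyl-5-vinyl-1,3-dioxolane-4-carbaldehyde | O=C[C@H]1OC(C)(C)O[C@@H]1C=C | intermediate
7 | 2-[(2Z)-but-2-en-1-yl]-4,4,5,5-tetramethyl-1,3,2-dioxaborolane ((Z)-crotylboronic acid pinacol ester) | C/C=C\CB1OC(C)(C)C(C)(C)O1 | starting material
8 | (1R,2S)-1-[(4R,5R)-2,2-dimethyl-5-vinyl-1,3-dioxolan-4-yl]-2-methylbut-3-en-1-ol | C=C[C@H](C)[C@@H](O)[C@H]1OC(C)(C)O[C@@H]1C=C | intermediate
9 | (3aR,4R,5S,7aR)-2,2,5-trimethyl-3a,4,5,7a-tetrahydro-1,3-benzodioxol-4-ol | C[C@H]1C=C[C@H]2OC(C)(C)O[C@@H]2[C@@H]1O | intermediate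
10 | (3aS,5S,7aR)-2,2,5-trimethyl-5,7a-dihydro-1,3-benzodioxol-4(3aH)-one | C[C@H]1C=C[C@H]2OC(C)(C)O[C@@H]2C1=O | intermediate
11 | (R)-but-3-yn-2-ol | C#C[C@@H](C)O | starting material
12 | (R)-(but-3-yn-2-yloxy)(tert-butyl)dimethylsilane | C#C[C@@H](C)O[Si](C)(C)C(C)(C)C | intermediate
13 | lithium acetylide of 12 (not isolated) | [Li]C#C[C@@H](C)O[Si](C)(C)C(C)(C)C | intermediate
14 | dichlorocerium acetylide of 12 (not isolated) | Cl[Ce](Cl)C#C[C@@H](C)O[Si](C)(C)C(C)(C)C | intermediate
15 | (3aS,4R,5S,7aR)-4-[(3R)-3-(tert-butyldimethylsilyloxy)but-1-ynyl]-2,2,5-trimethyl-3a,4,5,7a-tetrahydro-1,3-benzodioxol-4-ol (C1 hydroxyl alpha, alkynyl beta) | C[C@H]1C=C[C@H]2OC(C)(C)O[C@@H]2[C@]1(O)C#C[C@@H](C)O[Si](C)(C)C(C)(C)C | intermediate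
16 | triethylsilyl ether of 15 | C[C@H]1C=C[C@H]2OC(C)(C)O[C@@H]2[C@]1(O[Si](CC)(CC)CC)C#C[C@@H](C)O[Si](C)(C)C(C)(C)C | intermediate
17 | bromoform | BrC(Br)Br | starting material
18 | gem-dibromocyclopropane: 7,7-dibromobicyclo[4.1.0]heptane core, CBr2 (C8) cis-fused across C7 and C9 on the beta face, other groups as in 16 | C[C@H]1[C@H]2[C@H](C2(Br)Br)[C@H]3OC(C)(C)O[C@@H]3[C@]1(O[Si](CC)(CC)CC)C#C[C@@H](C)O[Si](C)(C)C(C)(C)C | intermediate
19 | ring-expanded 8-bromocyclohept-7-en-9-ol: 9-hydroxyl beta, 1-O-triethylsilyl, 5,6-O-isopropylidene, 4-O-tert-butyldimethylsilyl butynyl side chain | C[C@H]1[C@H](O)C(Br)=C[C@H]2OC(C)(C)O[C@@H]2[C@]1(O[Si](CC)(CC)CC)C#C[C@@H](C)O[Si](C)(C)C(C)(C)C | intermediate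
20 | 9-O-tert-butyldimethylsilyl ether of 19 | C[C@H]1[C@H](O[Si](C)(C)C(C)(C)C)C(Br)=C[C@H]2OC(C)(C)O[C@@H]2[C@]1(O[Si](CC)(CC)CC)C#C[C@@H](C)O[Si](C)(C)C(C)(C)C | intermediate
21 | 1,5,6-triol of the bromocycloheptene (9-O- and 4-O-silyl ethers kept, alkyne intact) | C[C@H]1[C@H](O[Si](C)(C)C(C)(C)C)C(Br)=C[C@@H](O)[C@H](O)[C@]1(O)C#C[C@@H](C)O[Si](C)(C)C(C)(C)C | intermediate
22 | (Z)-alkylidene cyclic carbonate spiro-fused at C1 (O1-C(=O)-O-C2=C3), not isolated | C[C@H]1[C@H](O[Si](C)(C)C(C)(C)C)C(Br)=C[C@@H](O)[C@H](O)[C@@]12OC(=O)O/C2=C\[C@@H](C)O[Si](C)(C)C(C)(C)C | intermediate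
23 | alpha-hydroxy ketone: 1,5,6-trihydroxy-2-oxo bromocycloheptene with the complete C2-C4 side chain (4-O-silyl) | C[C@H]1[C@H](O[Si](C)(C)C(C)(C)C)C(Br)=C[C@@H](O)[C@H](O)[C@]1(O)C(=O)C[C@@H](C)O[Si](C)(C)C(C)(C)C | intermediate
24 | methoxyallene (1-methoxypropa-1,2-diene) | COC=C=C | starting material
25 | 6-O-(2-bromo-1-methoxyprop-2-enyl) mixed acetal of 23 (acetal carbon as both epimers) | C[C@H]1[C@H](O[Si](C)(C)C(C)(C)C)C(Br)=C[C@@H](OC(OC)C(Br)=C)[C@H](O)[C@]1(O)C(=O)C[C@@H](C)O[Si](C)(C)C(C)(C)C | intermediate
26 | cyclised acetal that still carries bromine at C8 (not isolated) | C=C1C(OC)O[C@@H]2[C@H]1C(Br)[C@@H](O[Si](C)(C)C(C)(C)C)[C@H](C)[C@@](O)(C(=O)C[C@@H](C)O[Si](C)(C)C(C)(C)C)[C@H]2O | intermediate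
27 | bromoacetal 25 without the ring bromine (C7=C8 alkene, not isolated) | C[C@H]1[C@H](O[Si](C)(C)C(C)(C)C)C=C[C@@H](OC(OC)C(Br)=C)[C@H](O)[C@]1(O)C(=O)C[C@@H](C)O[Si](C)(C)C(C)(C)C | intermediate
28 | cis-fused 12-methoxy-13-methylene lactol ether (2-methoxy-3-methylenetetrahydrofuran fused at C6-C7; free C5 and C1 hydroxyls) | C=C1C(OC)O[C@@H]2[C@H]1C[C@@H](O[Si](C)(C)C(C)(C)C)[C@H](C)[C@@](O)(C(=O)C[C@@H](C)O[Si](C)(C)C(C)(C)C)[C@H]2O | intermediate
29 | (S)-2-methylbutanoic acid | OC(=O)[C@@H](C)CC | starting material
30 | 5-O-[(S)-2-methylbutanoyl] ester of 28 | C=C1C(OC)O[C@@H]2[C@H]1C[C@@H](O[Si](C)(C)C(C)(C)C)[C@H](C)[C@@](O)(C(=O)C[C@@H](C)O[Si](C)(C)C(C)(C)C)[C@H]2OC(=O)[C@@H](C)CC | intermediate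
31 | 4-O,9-O-bis(tert-butyldimethylsilyl) ether of the target (alpha-methylene lactone in place) | C=C1C(=O)O[C@@H]2[C@H]1C[C@@H](O[Si](C)(C)C(C)(C)C)[C@H](C)[C@@](O)(C(=O)C[C@@H](C)O[Si](C)(C)C(C)(C)C)[C@H]2OC(=O)[C@@H](C)CC | intermediate
32 | CNP0291806.4: (1S,4R,5S,6R,7S,9R,10S)-1,4,9-trihydroxy-5-[(2S)-2-methylbutanoyloxy]-2-oxo-4,5-seco-guai-11(13)-en-12,6-olide | C=C1C(=O)O[C@@H]2[C@H]1C[C@@H](O)[C@H](C)[C@@](O)(C(=O)C[C@@H](C)O)[C@H]2OC(=O)[C@@H](C)CC | target

Total step count: 21. Longest linear sequence: 20 steps (steps 1 to 8 and 10 to 21; step 9 prepares alkyne 12).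

Steps most likely to fail

Risk 1 (step 13, ring expansion). Water may take the bromoallyl cation with poor facial selectivity, which would give both C9 epimers. The fallback sets the C9 centre by a hydroxyl-directed reduction instead; it sets out from 19 (as the epimer mixture) and comes back at 21. The mixture is oxidised with Dess-Martin periodinane to the 2-bromo-enone F1. The triethylsilyl group is removed selectively (HF·pyridine, pyridine, THF, 0 °C) to give the beta-hydroxy ketone F2. Reduction with Me4NBH(OAc)3 in MeCN/AcOH (Evans-Saksena reduction) delivers hydride from the boron bound to the C1 oxygen, on the alpha face, and should give the anti-1,3-diol F3 with the C9 hydroxyl beta. The secondary hydroxyl is silylated (tert-butyldimethylsilyl chloride, imidazole, DMF) to give the tertiary alcohol F4, which loses its acetonide under the conditions of step 15 and gives 21.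

Risk 2 (step 10, acetylide addition). The addition to the cyclic ketone may show poor facial selectivity (equatorial attack). The fallback uses acyclic stereocontrol before ring closure; it sets out from 8 and comes back at 16. Alcohol 8 is oxidised (Dess-Martin periodinane, pyridine) to the acyclic ketone F5. The cerium acetylide 14 adds under Felkin-Anh control that is matched for both flanking stereocentres (anti to the C5-O bond and anti to the vinyl group on C10) to give the tertiary alcohol F6. Silylation with triethylsilyl triflate gives the diene F7. Ring-closing metathesis with the first-generation Grubbs catalyst RuCl2(=CHPh)(PCy3)2, which should spare the hindered internal alkyne, gives 16.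

Risk 3 (step 16, hydration of the alkyne). The carboxylative cyclisation may be slow at the hindered internal alkyne, or the amine base may cause beta-elimination of the silyloxy group from the product. The fallback builds the carbonate covalently and closes it with a gold catalyst under neutral conditions; it sets out from 20 and comes back at 23. The triethylsilyl ether of 20 is cleaved selectively (HF·pyridine, pyridine) to the tertiary alcohol F4. Its potassium alkoxide (KN(SiMe3)2) is acylated with di-tert-butyl dicarbonate to the tert-butyl carbonate F8. Ph3PAuNTf2 (cat., CH2Cl2) triggers 5-exo-dig attack of the carbonate carbonyl on the alkyne with loss of 2-methylpropene and gives the cyclic alkylidene carbonate F9. Mild aqueous hydrolysis (K2CO3, THF/H2O) gives the acetonide-protected alpha-hydroxy ketone F10, and removal of the acetonide as in step 15 gives 23.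

Further compounds
F1 | step 13 | 2-bromo-enone (C9 ketone) from oxidation of 19, 1-O-triethylsilyl | C[C@H]1C(=O)C(Br)=C[C@H]2OC(C)(C)O[C@@H]2[C@]1(O[Si](CC)(CC)CC)C#C[C@@H](C)O[Si](C)(C)C(C)(C)C
F2 | step 13 | beta-hydroxy bromo-enone (free C1 hydroxyl) | C[C@H]1C(=O)C(Br)=C[C@H]2OC(C)(C)O[C@@H]2[C@]1(O)C#C[C@@H](C)O[Si](C)(C)C(C)(C)C
F3 | step 13 | anti-1,3-diol (C9 hydroxyl beta, C1 hydroxyl alpha), acetonide kept | C[C@H]1[C@H](O)C(Br)=C[C@H]2OC(C)(C)O[C@@H]2[C@]1(O)C#C[C@@H](C)O[Si](C)(C)C(C)(C)C
F4 | step 13 | 9-O-tert-butyldimethylsilyl ether with free C1 hydroxyl, acetonide kept | C[C@H]1[C@H](O[Si](C)(C)C(C)(C)C)C(Br)=C[C@H]2OC(C)(C)O[C@@H]2[C@]1(O)C#C[C@@H](C)O[Si](C)(C)C(C)(C)C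
F5 | step 10 | (2S)-1-[(4S,5R)-2,2-dimethyl-5-vinyl-1,3-dioxolan-4-yl]-2-methylbut-3-en-1-one | C=C[C@H](C)C(=O)[C@H]1OC(C)(C)O[C@@H]1C=C
F6 | step 10 | acyclic tertiary propargylic alcohol (C1 configured as in 15) | C=C[C@H](C)[C@@](O)(C#C[C@@H](C)O[Si](C)(C)C(C)(C)C)[C@H]1OC(C)(C)O[C@@H]1C=C
F7 | step 10 | triethylsilyl ether of F6 | C=C[C@H](C)[C@@](O[Si](CC)(CC)CC)(C#C[C@@H](C)O[Si](C)(C)C(C)(C)C)[C@H]1OC(C)(C)O[C@@H]1C=C
F8 | step 16 | tert-butyl carbonate of F4 at the C1 oxygen | C[C@H]1[C@H](O[Si](C)(C)C(C)(C)C)C(Br)=C[C@H]2OC(C)(C)O[C@@H]2[C@]1(OC(=O)OC(C)(C)C)C#C[C@@H](C)O[Si](C)(C)C(C)(C)C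
F9 | step 16 | (Z)-alkylidene cyclic carbonate spiro-fused at C1, acetonide kept | C[C@H]1[C@H](O[Si](C)(C)C(C)(C)C)C(Br)=C[C@H]2OC(C)(C)O[C@@H]2[C@@]13OC(=O)O/C3=C\[C@@H](C)O[Si](C)(C)C(C)(C)C
F10 | step 16 | alpha-hydroxy ketone with the 5,6-acetonide kept | C[C@H]1[C@H](O[Si](C)(C)C(C)(C)C)C(Br)=C[C@H]2OC(C)(C)O[C@@H]2[C@]1(O)C(=O)C[C@@H](C)O[Si](C)(C)C(C)(C)C
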